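The route rests on cutting the two ring C–O bonds, C2–O and C5–O (C1 is the quaternary carbinol carbon, C3=C4 the ring alkene, C6 the ketone carbon), back to one O2 molecule and the ring diene of an achiral fulvene. The key step, a singlet-oxygen [4+2] cycloaddition, exploits the meso cis-2,5-dioxygenated cyclopent-3-ene ring: closing a 2,3-dioxabicyclo[2.2.1]heptene places both oxygens on one ring face in a single operation. Its precursor, 6-decylfulvene, already holds all sixteen skeletal carbons. Its exocyclic C1=C6 alkene survives the cycloaddition and later receives the C1 hydroxyl and the C6 oxygen from the face opposite the two acetates.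

Key step: step 3

Remark: locants follow the target numbering above (in fulvene nomenclature the two ring carbons attacked by oxygen are C1 and C4). Compounds 6–9 are racemic with one enantiomer drawn, and the target is meso. Cyclopentadiene is not sold as the monomer, so it is generated from its commercial dimer in step 1.

Step 1
Reactants: 1 dicyclopentadiene (commercial, mainly endo)
Product: 2 cyclopenta-1,3-diene
Conditions: neat, 170–180 °C, slow distillation through a short column, receiver at −78 °C; used at once
Reagents that add atoms: none
Why: Thermal retro-Diels–Alder cracking of the dimer should deliver two molecules of the volatile monomer, which is kept cold to suppress re-dimerisation; no stereocenter is involved.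

Step 2
Reactants: 2 cyclopenta-1,3-diene (2 equiv); 3 undecanal
Product: 4 6-decylfulvene
Conditions: pyrrolidine (0.2 equiv), MeOH/H2O 4:1, 0 → 20 °C, Ar; pentane extraction, rapid filtration through base-washed silica; used at once, cold and air-free
Reagents that add atoms: none
Why: Amine-catalysed fulvene condensation (Knoevenagel type): the aldehyde is activated as its pyrrolidinium ion, is attacked by cyclopentadiene and then loses pyrrolidine to form the C1=C6 bond with release of water, while catalytic amine in aqueous methanol should keep self-aldolisation of the enolisable aldehyde low; the product has no stereocenter.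

Step 3
Reactants: 4 6-decylfulvene; 5 dioxygen (as singlet oxygen, generated in the flask)
Product: 7 cis-2-undecylidenecyclopent-4-ene-1,3-diol (racemic), via endoperoxide 6 (not isolated)
Conditions: O2, 5,10,15,20-tetraphenylporphyrin (cat.), hν (visible), CH2Cl2, −78 °C; Ar purge, then thiourea (2.2 equiv) in MeOH, −78 → 20 °C
Reagents that add atoms: none
Why: Sensitised singlet oxygen adds across the termini of the s-cis ring diene of 4 (C2 and C5) in a concerted, suprafacial [4+2] cycloaddition, forming both C–O bonds at once and moving the ring alkene to C3=C4. The closest known reaction type is the photooxygenation of cyclopentadienes and 6-substituted fulvenes to 2,3-dioxabicyclo[2.2.1]hept-5-enes, followed by thiourea reduction of the peroxide to the cis-cyclopent-4-ene-1,3-diol. The single new ring, the peroxide bridge of the bicycle, is closed by cycloaddition (both of its new bonds made in the same event), not by cyclisation of a tethered chain. The two new stereocenters, C2 and C5, control each other through delivery of one O2 molecule to one face of the planar achiral diene, so only the cis arrangement can form; the product is racemic solely because the undecylidene group points toward one bridgehead or the other. The step needs periselectivity for the ring diene over ene oxygenation at the side-chain allylic CH2 and over [2+2] addition at C1=C6, which the locked s-cis geometry of the five-membered diene should secure, leaving the exocyclic alkene intact. It also needs the labile peroxide to outlive its own rearrangement, which is addressed by irradiating at −78 °C and adding thiourea before any warming, so that only the O–O bond is cleaved and both C–O bonds, hence the cis relation, pass into 7.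

Step 4
Reactants: 7 cis-2-undecylidenecyclopent-4-ene-1,3-diol
Product: 8 cis-2-undecylidenecyclopent-4-ene-1,3-diyl diacetate (racemic)
Conditions: Ac2O, pyridine, 4-(dimethylamino)pyridine (cat.), CH2Cl2, 0 → 20 °C; chromatography on base-washed silica
Reagents that add atoms: acetic anhydride, CC(=O)OC(C)=O
Why: Base-mediated O-acylation with nucleophilic catalysis should esterify both unhindered secondary alcohols under non-ionising conditions that spare the doubly allylic C–O bonds; no stereocenter is touched.

Step 5
Reactants: 8 cis-2-undecylidenecyclopent-4-ene-1,3-diyl diacetate
Product: 9 2-hydroxy-2-(1-hydroxyundecyl)cyclopent-4-ene-1,3-diyl diacetate (racemic; C1 hydroxyl trans to both acetoxy groups)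
Conditions: OsO4 (2 mol%), N-methylmorpholine N-oxide (1.05 equiv), acetone/H2O, 0 °C; Na2SO3 quench; taken on without delay
Reagents that add atoms: osmium tetroxide, O=[Os](=O)(=O)=O; N-methylmorpholine N-oxide, C[N+]1([O-])CCOCC1; water, O
Why: OsO4-catalysed syn-dihydroxylation ([3+2] addition with amine-oxide reoxidation): the trisubstituted exocyclic C1=C6 alkene is the more electron-rich of the two alkenes and should react ahead of the cis-disubstituted ring alkene when the oxidant is limited to one equivalent, and osmium should approach the face opposite the two allylic acetoxy groups (steric shielding reinforced by the usual anti preference of osmylation next to allylic oxygen), which sets the C1 hydroxyl trans to both acetates, while the C6 configuration follows from syn addition and is erased in step 6.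

Step 6
Reactants: 9 2-hydroxy-2-(1-hydroxyundecyl)cyclopent-4-ene-1,3-diyl diacetate
Product: 10 2-hydroxy-2-undecanoylcyclopent-4-ene-1,3-diyl diacetate (target, meso)
Conditions: 2-iodoxybenzoic acid (IBX, 1.5 equiv), DMSO, 20 °C
Reagents that add atoms: none
Why: Hypervalent-iodine oxidation of the secondary C6 carbinol: IBX converts 1,2-diols into α-hydroxy ketones without C–C cleavage and cannot oxidise the tertiary C1 alcohol, the neutral medium should leave the allylic acetates and the α-ketol untouched, and loss of the C6 stereocenter makes the product meso with C1, C2 and C5 unchanged.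

Compound list
1 | endo-dicyclopentadiene (3a,4,7,7a-tetrahydro-4,7-methanoindene; racemic, one enantiomer drawn) | C1C=C[C@H]2[C@@H]1[C@@H]3C[C@H]2C=C3 | starting material
2 | cyclopenta-1,3-diene | C1=CCC=C1 | intermediate
3 | undecanal | CCCCCCCCCCC=O | starting material
4 | 6-decylfulvene (5-undecylidenecyclopenta-1,3-diene; achiral) | CCCCCCCCCCC=C1C=CC=C1 | intermediate
5 | dioxygen | O=O | starting material
6 | 7-undecylidene-2,3-dioxabicyclo[2.2.1]hept-5-ene (racemic, one enantiomer drawn) | CCCCCCCCCC/C=C1/[C@@H]2C=C[C@H]1OO2 | intermediate
7 | cis-2-undecylidenecyclopent-4-ene-1,3-diol (both hydroxyls on one face; racemic, one enantiomer drawn) | CCCCCCCCCC/C=C1/[C@@H](O)C=C[C@H]1O | intermediate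
8 | cis-2-undecylidenecyclopent-4-ene-1,3-diyl diacetate (racemic, one enantiomer drawn) | CCCCCCCCCC/C=C1/[C@@H](OC(C)=O)C=C[C@H]1OC(C)=O | intermediate
9 | 2-hydroxy-2-(1-hydroxyundecyl)cyclopent-4-ene-1,3-diyl diacetate (ring hydroxyl trans to both cis acetoxy groups; racemic, one enantiomer drawn) | CCCCCCCCCC[C@H](O)[C@@]1(O)[C@@H](OC(C)=O)C=C[C@H]1OC(C)=O | intermediate
10 | 2-hydroxy-2-undecanoylcyclopent-4-ene-1,3-diyl diacetate (meso; acetoxy groups cis to each other and to the undecanoyl group, trans to the hydroxyl) | CCCCCCCCCCC(=O)[C@@]1(O)[C@@H](OC(C)=O)C=C[C@H]1OC(C)=O | target

Total step count: 6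
Longest linear sequence: 6 steps (1 → 2 → 4 → 7 → 8 → 9 → 10)

Steps most likely to fail

Step 3. The bicyclic peroxide may rearrange thermally before the reductant cleaves the O–O bond, or the fulvene may be lost to ene oxygenation of the side-chain CH2 or to oligomerisation. The fallback reaches diol 7 without any peroxide, sets out from undecanal 3 and returns at 7. The lithium enolate of commercial racemic 4-(tert-butyldimethylsilyloxy)cyclopent-2-en-1-one F1 (LiN(iPr)2, THF, −78 °C) would add to 3 to give the trans aldol 5-(1-hydroxyundecyl)-4-(tert-butyldimethylsilyloxy)cyclopent-2-en-1-one F2. Mesylation (MsCl, Et3N, CH2Cl2, 0 °C) to the mesylate 1-[2-oxo-5-(tert-butyldimethylsilyloxy)cyclopent-3-enyl]undecyl methanesulfonate F3 and elimination with DBU should give the cross-conjugated dienone 4-(tert-butyldimethylsilyloxy)-5-undecylidenecyclopent-2-en-1-one F4. Its E and Z isomers both converge on racemic 7 once the ring is symmetrised. Luche reduction (NaBH4, CeCl3·7H2O, MeOH, −78 °C), with hydride arriving anti to the silyloxy group, should give cis-4-(tert-butyldimethylsilyloxy)-5-undecylidenecyclopent-2-en-1-ol F5, and Bu4NF in THF would free diol 7. The cis relation then comes from a substrate-controlled reduction instead of from the peroxide bridge.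

Step 5. Osmylation of the ring alkene may compete with that of the exocyclic alkene, over-oxidation to a tetraol may occur, or an acetyl group may shift to the new C6 hydroxyl. The fallback sets out from diacetate 8 and returns at target 10, bypassing 9. RuO4-catalysed ketohydroxylation (RuCl3 cat., KHSO5 as its commercial triple salt 2KHSO5·KHSO4·K2SO4, NaHCO3, EtOAc/MeCN/H2O, 20 °C) would install the C1 hydroxyl and the C6 ketone in one operation. The more electrophilic oxidant should favour the trisubstituted alkene more strongly and again add anti to the acetates. No free C6 hydroxyl is ever present to accept an acetyl group. No compound outside the list is formed (F0).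

Step 2. Self-aldol condensation of undecanal under amine catalysis, or dimerisation and double-bond isomerisation of the mono-alkyl fulvene, may erode the condensation. The fallback makes the same fulvene by alkylation–elimination, sets out from undecanal 3 and cyclopentadiene 2 and returns at 4. Acetyl chloride with catalytic ZnCl2 would convert 3 into 1-chloroundecyl acetate F6. NaH in THF would convert 2 into sodium cyclopentadienide F7. Alkylation at −40 °C should give 5-(1-acetoxyundecyl)cyclopenta-1,3-diene F8 (with its double-bond isomers), and Et3N would eliminate acetic acid to give 4 under non-aldolising conditions.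

Further compounds
F1 | step 3 | 4-(tert-butyldimethylsilyloxy)cyclopent-2-en-1-one (racemic, commercial) | O=C1C=C[C@@H](O[Si](C)(C)C(C)(C)C)C1
F2 | step 3 | trans-5-(1-hydroxyundecyl)-4-(tert-butyldimethylsilyloxy)cyclopent-2-en-1-one (racemic, carbinol epimers) | O=C1C=C[C@@H](O[Si](C)(C)C(C)(C)C)[C@@H]1C(O)CCCCCCCCCC
F3 | step 3 | 1-[trans-2-oxo-5-(tert-butyldimethylsilyloxy)cyclopent-3-enyl]undecyl methanesulfonate (racemic, epimers) | O=C1C=C[C@@H](O[Si](C)(C)C(C)(C)C)[C@@H]1C(OS(C)(=O)=O)CCCCCCCCCC
F4 | step 3 | 4-(tert-butyldimethylsilyloxy)-5-undecylidenecyclopent-2-en-1-one (racemic, E/Z mixture) | O=C1C=C[C@@H](O[Si](C)(C)C(C)(C)C)C1=CCCCCCCCCCC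
F5 | step 3 | cis-4-(tert-butyldimethylsilyloxy)-5-undecylidenecyclopent-2-en-1-ol (racemic, E/Z mixture) | O[C@H]1C=C[C@@H](O[Si](C)(C)C(C)(C)C)C1=CCCCCCCCCCC
F0 | step 5 | none | none
F6 | step 2 | 1-chloroundecyl acetate (racemic) | CCCCCCCCCCC(Cl)OC(C)=O
F7 | step 2 | sodium cyclopentadienide | [Na+].[cH-]1cccc1
F8 | step 2 | 5-(1-acetoxyundecyl)cyclopenta-1,3-diene (racemic, with double-bond isomers) | CCCCCCCCCCC(OC(C)=O)C1C=CC=C1
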